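**Target check.** The SMILES reads as (1R,2S)-1,3-dihydroxy-1-(7-methoxy-2-oxo-2H-chromen-6-yl)-3-methylbutan-2-yl (2R)-2-methylbutanoate. Side-chain numbering used below: C1 benzylic (R, free OH), C2 (S, ester), C3 (CMe2OH). The C1 and C2 oxygens are syn in the zigzag drawing.

**Retrosynthetic overview**
- Target ⇐ aryl ketone at C1: the last step is a catalyst-controlled ketone reduction that sets C1 (R), syn to C2.
- Aryl ketone ⇐ free α-ketol + (2R)-2-methylbutanoic acid: at the ketol stage the C2 hydroxyl is the only one that can be acylated, so no protecting groups are needed.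
- Key C1–C2 disconnection: ketol ⇐ 7-methoxycoumarin-6-carbaldehyde used as an acyl anion equivalent (chiral carbene, Breslow intermediate) + 2-hydroxy-2-methylpropanal as acceptor; this bond formation also sets C2.
- Aldehyde ⇐ 6-bromo-7-methoxycoumarin (Pd formylation) ⇐ 5-bromo-2-hydroxy-4-methoxybenzaldehyde + stabilised ylide.
- Ring order: the benzene ring is bought; the lactone (pyranone) ring of the coumarin is the only ring formed, in step 1.

**Assumption:** the (5S)-configured triazolium precatalyst of step 4 is taken to direct Si-face attack on the acceptor aldehyde, giving the (2R)-ketol; if a first run shows the opposite sense, its (5R) mirror image is used and nothing else changes.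

**Step 1**
Reactants: 1 5-bromo-2-hydroxy-4-methoxybenzaldehyde; 2 ethyl 2-(triphenylphosphoranylidene)acetate
Product: 4 6-bromo-7-methoxy-2H-chromen-2-one, via cinnamate ester 3 (not isolated)
Conditions: 2 (1.2 equiv), PhNEt2, reflux (215 °C), 4 h
Reagents that add atoms: none
Why: Wittig olefination of the salicylaldehyde gives cinnamate 3, which at this temperature isomerises from E to Z and lactonises with loss of ethanol (Wittig–lactonisation coumarin synthesis), so bromine sits unambiguously at C6 and methoxy at C7.

**Step 2**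
Reactants: 4 6-bromo-7-methoxy-2H-chromen-2-one
Product: 5 7-methoxy-2-oxo-2H-chromene-6-carbaldehyde
Conditions: Pd(OAc)2 (1 mol%), di(1-adamantyl)-n-butylphosphine (3 mol%), TMEDA (0.75 equiv), CO/H2 (1:1, 5 bar), toluene, 100 °C
Reagents that add atoms: carbon monoxide, [C-]#[O+]
Why: Palladium-catalysed reductive carbonylation (formylation) of the aryl bromide, in which oxidative addition, CO insertion and hydrogenolysis by H2 with TMEDA as HBr acceptor give the aldehyde, while lactone and enoate are inert under the CO-saturated conditions.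

**Step 3**
Reactants: 6 2-methylbut-3-en-2-ol
Product: 8 2-hydroxy-2-methylpropanal, via secondary ozonide 7 (not isolated)
Conditions: O3, CH2Cl2, −78 °C; then PPh3 (1.1 equiv), −78 °C to 20 °C; short-path distillation, used fresh
Reagents that add atoms: ozone, [O-][O+]=O
Why: Ozonolysis by the Criegee mechanism gives ozonide 7, which PPh3 reduces to the aldehyde and formaldehyde, the tertiary alcohol being untouched and the formaldehyde (a competing acceptor in step 4) leaving on distillation.

**Step 4**
Reactants: 5 7-methoxy-2-oxo-2H-chromene-6-carbaldehyde; 8 2-hydroxy-2-methylpropanal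
Product: 10 6-[(2R)-2,3-dihydroxy-3-methylbutanoyl]-7-methoxy-2H-chromen-2-one, via Breslow enaminol 9 (not isolated)
Conditions: (5S)-5-(hydroxydiphenylmethyl)-2-(pentafluorophenyl)-6,7-dihydro-5H-pyrrolo[2,1-c][1,2,4]triazol-2-ium tetrafluoroborate (10 mol%), Rb2CO3 (10 mol%), 8 (3 equiv), THF, 18 °C
Reagents that add atoms: none
Why: Proposed new method: the carbene adds to 5 to give Breslow enaminol 9, a chiral acyl anion equivalent whose hydroxydiphenylmethyl arm hydrogen-bonds the carbonyl of 8 and steers Si-face attack to set C2 as (R), while chemoselectivity follows from 8 having a fully substituted α-carbon (it cannot become the donor) and 5 carrying an ortho methoxy group (a poor acceptor, so little homo-benzoin), the aryl ketone also being the thermodynamic ketol; the closest known reactions are the enantioselective homo-benzoin condensation with this bifunctional triazolium class and the chemoselective cross-benzoin of ortho-substituted benzaldehydes with aliphatic aldehydes.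

**Step 5**
Reactants: 10 6-[(2R)-2,3-dihydroxy-3-methylbutanoyl]-7-methoxy-2H-chromen-2-one; 11 (2R)-2-methylbutanoic acid
Product: 12 (2R)-3-hydroxy-1-(7-methoxy-2-oxo-2H-chromen-6-yl)-3-methyl-1-oxobutan-2-yl (2R)-2-methylbutanoate
Conditions: 11 (1.5 equiv), DCC (1.6 equiv), DMAP (0.1 equiv), CH2Cl2, 0 °C to 20 °C
Reagents that add atoms: none
Why: Steglich esterification acylates only the secondary ketol hydroxyl because the tertiary hydroxyl is inert under carbodiimide/DMAP at this temperature, and catalytic DMAP at 0 °C keeps both the acid α-centre and C2 from epimerising (no new stereocentre is formed).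

**Step 6**
Reactants: 12 (2R)-3-hydroxy-1-(7-methoxy-2-oxo-2H-chromen-6-yl)-3-methyl-1-oxobutan-2-yl (2R)-2-methylbutanoate
Product: 13 (1R,2S)-1,3-dihydroxy-1-(7-methoxy-2-oxo-2H-chromen-6-yl)-3-methylbutan-2-yl (2R)-2-methylbutanoate
Conditions: RuCl[(S,S)-TsDPEN](p-cymene) (2 mol%), HCO2H/Et3N (5:2), CH2Cl2, 25 °C
Reagents that add atoms: none
Why: Noyori–Ikariya asymmetric transfer hydrogenation, in which the (S,S) catalyst adds hydride in the same spatial sense that turns acetophenone into (S)-1-phenylethanol (here (1R) by the priority rules) and is matched with the (2R) centre (the pairing that takes (R)-benzoin to syn-(R,R)-hydrobenzoin and that the Felkin–Anh model also favours), so the syn (1R,2S) product forms while the acidic medium suppresses 1,2-acyl migration and leaves ester, lactone and enoate untouched.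

**Compound list**
1 | 5-bromo-2-hydroxy-4-methoxybenzaldehyde | O=Cc1cc(Br)c(OC)cc1O | starting material
2 | ethyl 2-(triphenylphosphoranylidene)acetate | CCOC(=O)C=P(c1ccccc1)(c1ccccc1)c1ccccc1 | starting material
3 | ethyl (E)-3-(5-bromo-2-hydroxy-4-methoxyphenyl)prop-2-enoate (first-formed cinnamate; isomerises and lactonises in the flask) | CCOC(=O)/C=C/c1cc(Br)c(OC)cc1O | intermediate
4 | 6-bromo-7-methoxy-2H-chromen-2-one | COc1cc2oc(=O)ccc2cc1Br | intermediate
5 | 7-methoxy-2-oxo-2H-chromene-6-carbaldehyde | COc1cc2oc(=O)ccc2cc1C=O | intermediate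
6 | 2-methylbut-3-en-2-ol | C=CC(C)(C)O | starting material
7 | 2-(1,2,4-trioxolan-3-yl)propan-2-ol (secondary ozonide, racemic) | CC(C)(O)C1OCOO1 | intermediate
8 | 2-hydroxy-2-methylpropanal | CC(C)(O)C=O | intermediate
9 | (5S)-3-[hydroxy(7-methoxy-2-oxo-2H-chromen-6-yl)methylidene]-5-(hydroxydiphenylmethyl)-2-(pentafluorophenyl)-2,5,6,7-tetrahydro-3H-pyrrolo[2,1-c][1,2,4]triazole (catalyst-bound Breslow enaminol of 5) | OC(c1ccccc1)(c1ccccc1)[C@@H]1CCC2=NN(c3c(F)c(F)c(F)c(F)c3F)C(=C(O)c3cc4ccc(=O)oc4cc3OC)N12 | intermediate
10 | 6-[(2R)-2,3-dihydroxy-3-methylbutanoyl]-7-methoxy-2H-chromen-2-one | O[C@@H](C(=O)c1cc2ccc(=O)oc2cc1OC)C(C)(C)O | intermediate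
11 | (2R)-2-methylbutanoic acid | CC[C@@H](C)C(=O)O | starting material
12 | (2R)-3-hydroxy-1-(7-methoxy-2-oxo-2H-chromen-6-yl)-3-methyl-1-oxobutan-2-yl (2R)-2-methylbutanoate | CC[C@@H](C)C(=O)O[C@@H](C(=O)c1cc2ccc(=O)oc2cc1OC)C(C)(C)O | intermediate
13 | (1R,2S)-1,3-dihydroxy-1-(7-methoxy-2-oxo-2H-chromen-6-yl)-3-methylbutan-2-yl (2R)-2-methylbutanoate | CC[C@@H](C)C(=O)O[C@@H]([C@H](O)c1cc2ccc(=O)oc2cc1OC)C(C)(C)O | target

**Step count.** Total: 6 steps. Longest linear sequence: 5 steps (1, 2, 4, 5, 6); step 3 is a one-step side branch.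

**Three steps most likely to fail, with fallbacks**

Step 4 (enantioselective cross-benzoin; risk of low ee, homo-benzoin or low conversion). The fallback sets out from 5 (with 8) and comes back at 12. The same coupling is run with the achiral precatalyst 2-(pentafluorophenyl)-6,7-dihydro-5H-pyrrolo[2,1-c][1,2,4]triazol-2-ium tetrafluoroborate and Et3N in THF, giving racemic 6-(2,3-dihydroxy-3-methylbutanoyl)-7-methoxy-2H-chromen-2-one F1. Esterification with 11 under the step 5 conditions gives 12 together with its C2 epimer, (2S)-3-hydroxy-1-(7-methoxy-2-oxo-2H-chromen-6-yl)-3-methyl-1-oxobutan-2-yl (2R)-2-methylbutanoate F2. The two are diastereomers and are separated by chromatography or crystallisation, so the acid of the target itself serves as the resolving agent. The same separation also upgrades material from step 4 if its ee is incomplete.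

Step 6 (hindered ketone; facial selectivity and acyl migration). The fallback sets out from 12 and comes back at 13, replacing catalyst control by substrate control. Et2BOMe in THF/MeOH at −78 °C turns the tertiary hydroxyl into (2R)-3-[(diethylboranyl)oxy]-1-(7-methoxy-2-oxo-2H-chromen-6-yl)-3-methyl-1-oxobutan-2-yl (2R)-2-methylbutanoate F3, in which boron chelates the ketone oxygen in a six-membered ring. NaBH4 then attacks this chelate from outside, anti to the pseudo-axial acyloxy group at C2 (Narasaka–Prasad-type 1,3-chelation control), which is expected to give the same syn (1R,2S) arrangement. Methanolic work-up returns 13.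

Step 2 (pressure formylation on an electron-rich, ortho-substituted bromide bearing a lactone). The fallback sets out from 4 and comes back at 5. Suzuki–Miyaura coupling of 4 with potassium vinyltrifluoroborate (PdCl2(dppf), Cs2CO3, THF/H2O, 70 °C) gives 6-ethenyl-7-methoxy-2H-chromen-2-one F4. Lemieux–Johnson cleavage (OsO4 cat., NaIO4, 2,6-lutidine, dioxane/H2O) of the electron-rich styrene, which reacts much faster than the electron-poor C3–C4 double bond of the coumarin, then gives 5.

**Further compounds**
F1 | step 4 | racemic 6-(2,3-dihydroxy-3-methylbutanoyl)-7-methoxy-2H-chromen-2-one | OC(C(=O)c1cc2ccc(=O)oc2cc1OC)C(C)(C)O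
F2 | step 4 | (2S)-3-hydroxy-1-(7-methoxy-2-oxo-2H-chromen-6-yl)-3-methyl-1-oxobutan-2-yl (2R)-2-methylbutanoate | CC[C@@H](C)C(=O)O[C@H](C(=O)c1cc2ccc(=O)oc2cc1OC)C(C)(C)O
F3 | step 6 | (2R)-3-[(diethylboranyl)oxy]-1-(7-methoxy-2-oxo-2H-chromen-6-yl)-3-methyl-1-oxobutan-2-yl (2R)-2-methylbutanoate | CC[C@@H](C)C(=O)O[C@@H](C(=O)c1cc2ccc(=O)oc2cc1OC)C(C)(C)OB(CC)CC
F4 | step 2 | 6-ethenyl-7-methoxy-2H-chromen-2-one | COc1cc2oc(=O)ccc2cc1C=C
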